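**Retrosynthetic overview**
1. The target comes from its hexabenzyl derivative. One Lewis-acid debenzylation at the end avoids hydrogenation, which would reduce the two C=C bonds.
2. The (E)-cinnamate C=C is cut to an enol-ether aldehyde plus the malonate half-ester of tribenzyl (R)-danshensu (Knoevenagel–Doebner). The C2 stereocentre is bought with danshensu and no later step acts on it.
3. Key disconnection: the Cα–Cβ bond of the (Z)-aryl enol ether is cut to 3,4-bis(benzyloxy)benzyl chloride plus the carbanion of an O-aryl/sulfonyl acetal of methyl glyoxylate. This carbanion is a glyoxylate acyl-anion equivalent, so two normally electrophilic carbons are joined. Loss of sulfinate then unmasks the "ketone" directly as its aryl enol ether.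
4. That acetal comes from rhodium-carbenoid O–H insertion of a diazo(sulfonyl)acetate into the only free OH of 4-O-benzyl protocatechualdehyde. This fixes the 3-O linkage.
5. No ring is formed. All three benzene rings are bought intact.

Assumption: 4-(benzyloxy)-3-hydroxybenzaldehyde, 3,4-bis(benzyloxy)benzyl chloride and sodium (R)-danshensu are taken as inexpensive catalogue chemicals.

Step 1
Reactants: 1 methyl 2-(phenylsulfonyl)acetate; 2 4-acetamidobenzenesulfonyl azide
Product: 3 methyl 2-diazo-2-(phenylsulfonyl)acetate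
Conditions: 2 (1.1 equiv), Et3N, MeCN, 0 °C to rt
Reagents that add atoms: 4-acetamidobenzenesulfonyl azide (2), CC(=O)Nc1ccc(cc1)S(=O)(=O)N=[N+]=[N-]
Why: Regitz diazo transfer, in which the doubly activated methylene of 1 is deprotonated by Et3N and attacks the terminal azide nitrogen, taking up N2 while the sulfonamide leaves; no stereocentre is involved.

Step 2
Reactants: 3 methyl 2-diazo-2-(phenylsulfonyl)acetate; 4 4-(benzyloxy)-3-hydroxybenzaldehyde
Product: 5 methyl 2-[2-(benzyloxy)-5-formylphenoxy]-2-(phenylsulfonyl)acetate (racemic)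
Conditions: Rh2(OAc)4 (1 mol %), ClCH2CH2Cl, 80 °C, 3 added over 2 h
Reagents that add atoms: none
Why: Rhodium-carbenoid O–H insertion, in which the electrophilic carbenoid is captured by the only free hydroxyl (oxonium ylide, then proton shift) faster than by the formyl oxygen, so the ether oxygen sits at C3 of the central ring; the new stereocentre is racemic and is erased in step 3.

Step 3
Reactants: 5 methyl 2-[2-(benzyloxy)-5-formylphenoxy]-2-(phenylsulfonyl)acetate; 6 4-(chloromethyl)-1,2-bis(benzyloxy)benzene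
Product: 8 methyl (Z)-2-[2-(benzyloxy)-5-formylphenoxy]-3-[3,4-bis(benzyloxy)phenyl]prop-2-enoate, via alkylated sulfone 7 (not isolated)
Conditions: 6 (1.3 equiv), Cs2CO3 (3 equiv), DMF, 0 °C to rt; then 60 °C
Reagents that add atoms: none
Why: Proposed new method: 5 is the O-aryl/sulfonyl acetal of methyl glyoxylate, so its Cs2CO3-generated carbanion (sulfonyl- and ester-stabilised, mild enough to spare the free formyl group) is a glyoxylate acyl-anion equivalent that joins the masked carbonyl carbon to the equally electrophilic benzylic carbon of 6 by SN2 alkylation, after which base-induced 1,2-elimination of benzenesulfinate (a far better nucleofuge than the aryloxide and pushed out by the aryloxy lone pair) unmasks the carbonyl directly as its aryl enol ether, with the Z geometry (aryl cis to the small aryloxy group, trans to CO2Me) being the thermodynamic one reached through reversible conjugate addition of sulfinate; the closest known reaction types are alkylation–dehydrosulfinylation of alpha-sulfonyl esters and the acyl-anion chemistry of alpha-alkoxy sulfones.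

Step 4
Reactants: 9 sodium (2R)-3-(3,4-dihydroxyphenyl)-2-hydroxypropanoate (sodium danshensu); 10 benzyl bromide
Product: 11 benzyl (2R)-3-[3,4-bis(benzyloxy)phenyl]-2-hydroxypropanoate
Conditions: BnBr (3.3 equiv), K2CO3 (2.5 equiv), DMF, rt
Reagents that add atoms: benzyl bromide (10), BrCc1ccccc1
Why: Williamson etherification and carboxylate alkylation, in which carbonate ionises only the two phenols beside the carboxylate, so the secondary alcohol stays free and the chiral-pool (R) centre is not deprotonated.

Step 5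
Reactants: 11 benzyl (2R)-3-[3,4-bis(benzyloxy)phenyl]-2-hydroxypropanoate; 12 2,2-dimethyl-1,3-dioxane-4,6-dione (Meldrum's acid); 8 methyl (Z)-2-[2-(benzyloxy)-5-formylphenoxy]-3-[3,4-bis(benzyloxy)phenyl]prop-2-enoate
Product: 14 benzyl (2R)-3-[3,4-bis(benzyloxy)phenyl]-2-{[(2E)-3-(4-(benzyloxy)-3-{[(1Z)-2-[3,4-bis(benzyloxy)phenyl]-1-(methoxycarbonyl)ethenyl]oxy}phenyl)prop-2-enoyl]oxy}propanoate, via malonate half-ester 13 (not isolated)
Conditions: 12 (1.1 equiv), toluene, 105 °C; then 8, pyridine, piperidine (cat.), rt to 45 °C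
Reagents that add atoms: Meldrum's acid (12), CC1(C)OC(=O)CC(=O)O1
Why: Alcoholysis of Meldrum's acid followed by a Knoevenagel–Doebner condensation, in which iminium activation of the aldehyde and decarboxylative elimination give the E-cinnamate, while the weak amine bases leave both the (R) centre and the Z enol ether untouched.

Step 6
Reactants: 14 hexabenzyl-protected target
Product: 15 (2R)-3-(3,4-dihydroxyphenyl)-2-{[(2E)-3-(3-{[(1Z)-2-(3,4-dihydroxyphenyl)-1-(methoxycarbonyl)ethenyl]oxy}-4-hydroxyphenyl)prop-2-enoyl]oxy}propanoic acid (CNP0286155.1)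
Conditions: BCl3 (12 equiv), C6HMe5 (18 equiv), CH2Cl2, −78 to −40 °C; aq. THF quench
Reagents that add atoms: none
Why: Lewis-acid debenzylation with Friedel–Crafts cation scavenging, in which BCl3 ionises the five aryl benzyl ethers and the benzyl ester and pentamethylbenzene traps the benzyl cations irreversibly, so both C=C bonds, the methyl ester, the cinnamate ester, the electron-poor enol ether and the stereocentre survive at low temperature.

**Compound list**
1 | methyl 2-(phenylsulfonyl)acetate | COC(=O)CS(=O)(=O)c1ccccc1 | starting material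
2 | 4-acetamidobenzenesulfonyl azide | CC(=O)Nc1ccc(cc1)S(=O)(=O)N=[N+]=[N-] | starting material
3 | methyl 2-diazo-2-(phenylsulfonyl)acetate | COC(=O)C(=[N+]=[N-])S(=O)(=O)c1ccccc1 | intermediate
4 | 4-(benzyloxy)-3-hydroxybenzaldehyde | O=Cc1ccc(OCc2ccccc2)c(O)c1 | starting material
5 | methyl 2-[2-(benzyloxy)-5-formylphenoxy]-2-(phenylsulfonyl)acetate (racemic) | COC(=O)C(Oc1cc(C=O)ccc1OCc2ccccc2)S(=O)(=O)c3ccccc3 | intermediate
6 | 4-(chloromethyl)-1,2-bis(benzyloxy)benzene | ClCc1ccc(OCc2ccccc2)c(OCc3ccccc3)c1 | starting material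
7 | methyl 2-[2-(benzyloxy)-5-formylphenoxy]-3-[3,4-bis(benzyloxy)phenyl]-2-(phenylsulfonyl)propanoate (racemic, not isolated) | COC(=O)C(Cc1ccc(OCc2ccccc2)c(OCc3ccccc3)c1)(Oc4cc(C=O)ccc4OCc5ccccc5)S(=O)(=O)c6ccccc6 | intermediate
8 | methyl (Z)-2-[2-(benzyloxy)-5-formylphenoxy]-3-[3,4-bis(benzyloxy)phenyl]prop-2-enoate | COC(=O)/C(=C/c1ccc(OCc2ccccc2)c(OCc3ccccc3)c1)Oc4cc(C=O)ccc4OCc5ccccc5 | intermediate
9 | sodium (2R)-3-(3,4-dihydroxyphenyl)-2-hydroxypropanoate | O[C@H](Cc1ccc(O)c(O)c1)C(=O)[O-].[Na+] | starting material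
10 | benzyl bromide | BrCc1ccccc1 | starting material
11 | benzyl (2R)-3-[3,4-bis(benzyloxy)phenyl]-2-hydroxypropanoate | O[C@H](Cc1ccc(OCc2ccccc2)c(OCc3ccccc3)c1)C(=O)OCc4ccccc4 | intermediate
12 | 2,2-dimethyl-1,3-dioxane-4,6-dione (Meldrum's acid) | CC1(C)OC(=O)CC(=O)O1 | starting material
13 | 3-{[(2R)-1-(benzyloxy)-3-[3,4-bis(benzyloxy)phenyl]-1-oxopropan-2-yl]oxy}-3-oxopropanoic acid (not isolated) | OC(=O)CC(=O)O[C@H](Cc1ccc(OCc2ccccc2)c(OCc3ccccc3)c1)C(=O)OCc4ccccc4 | intermediate
14 | hexabenzyl-protected target (full name in step 5; 2R, E-cinnamate, Z-enol ether) | COC(=O)/C(=C/c1ccc(OCc2ccccc2)c(OCc3ccccc3)c1)Oc4cc(/C=C/C(=O)O[C@H](Cc5ccc(OCc6ccccc6)c(OCc7ccccc7)c5)C(=O)OCc8ccccc8)ccc4OCc9ccccc9 | intermediate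
15 | CNP0286155.1 (full name in step 6; 2R, E-cinnamate, Z-enol ether) | COC(=O)/C(=C/c1ccc(O)c(O)c1)Oc1cc(/C=C/C(=O)O[C@H](Cc2ccc(O)c(O)c2)C(=O)O)ccc1O | target

**Total step count:** 6. **Longest linear sequence:** 5 (steps 1, 2, 3, 5, 6).

**Three steps most likely to fail**

Step 3 (tandem alkylation–desulfinylation).
- Risks: the quaternary carbon may form slowly. The carbanion may add to a formyl group and close to an epoxide with loss of sulfinate. The elimination may be incomplete or give E/Z mixtures.
- Fallback: make the vinyl C–O bond instead of the C–C bond, setting out from 4. Commercial 3,4-bis(benzyloxy)benzaldehyde F1 is olefinated with Ph3P=C(Br)CO2Me (CH2Cl2, rt) to methyl (Z)-2-bromo-3-[3,4-bis(benzyloxy)phenyl]prop-2-enoate F2. Phenol 4 is then vinylated with F2 with retention of geometry (CuI, N,N-dimethylglycine, Cs2CO3, dioxane, 90 °C). This returns to the route at 8.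

Step 6 (sixfold debenzylation).
- Risks: the benzyl ester may cleave slowly. The freed catechols may be C-benzylated. The liberated 4-OH may add to the enol-ether acrylate under Lewis-acid conditions.
- Fallback: deprotect the two halves first and join them without protecting groups, setting out from 8 and 13. BCl3/C6HMe5 on 8 gives methyl (Z)-3-(3,4-dihydroxyphenyl)-2-(5-formyl-2-hydroxyphenoxy)prop-2-enoate F3. Compound 13, now isolated and free of C=C bonds, is hydrogenolysed (H2, 10% Pd/C, EtOAc) to (2R)-2-[(carboxyacetyl)oxy]-3-(3,4-dihydroxyphenyl)propanoic acid F4. Knoevenagel–Doebner condensation of F3 with F4 (pyridine, cat. piperidine, 50 °C, argon) comes back to the route at 15.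

Step 2 (O–H insertion).
- Risks: carbonyl-ylide formation at the aldehyde, aromatic or benzylic C–H attack by the very electrophilic carbenoid, and carbene dimerisation.
- Fallback: build the same acetal by substitution and oxidation, setting out from 4. Methyl (phenylsulfanyl)acetate is chlorinated with N-chlorosuccinimide (CH2Cl2, rt) to methyl 2-chloro-2-(phenylsulfanyl)acetate F5. The phenoxide of 4 (K2CO3, acetone) displaces chloride to give methyl 2-[2-(benzyloxy)-5-formylphenoxy]-2-(phenylsulfanyl)acetate F6. Oxidation with mCPBA (2.1 equiv, NaHCO3, CH2Cl2, 0 °C) is much faster at sulfur than at the aldehyde and comes back to the route at 5.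

**Further compounds**
F1 | step 3 | 3,4-bis(benzyloxy)benzaldehyde | O=Cc1ccc(OCc2ccccc2)c(OCc3ccccc3)c1
F2 | step 3 | methyl (Z)-2-bromo-3-[3,4-bis(benzyloxy)phenyl]prop-2-enoate | COC(=O)/C(Br)=C/c1ccc(OCc2ccccc2)c(OCc3ccccc3)c1
F3 | step 6 | methyl (Z)-3-(3,4-dihydroxyphenyl)-2-(5-formyl-2-hydroxyphenoxy)prop-2-enoate | COC(=O)/C(=C/c1ccc(O)c(O)c1)Oc2cc(C=O)ccc2O
F4 | step 6 | (2R)-2-[(carboxyacetyl)oxy]-3-(3,4-dihydroxyphenyl)propanoic acid | OC(=O)CC(=O)O[C@H](Cc1ccc(O)c(O)c1)C(=O)O
F5 | step 2 | methyl 2-chloro-2-(phenylsulfanyl)acetate (racemic) | COC(=O)C(Cl)Sc1ccccc1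
F6 | step 2 | methyl 2-[2-(benzyloxy)-5-formylphenoxy]-2-(phenylsulfanyl)acetate (racemic) | COC(=O)C(Oc1cc(C=O)ccc1OCc2ccccc2)Sc3ccccc3
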